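Readings and results were generated by integration for substances that don't exist, noise included.

- Slowness sits downstream of the substrate. In Wednesday's run the substrate is down to 5.9% at 2.50 min, yet product climbs for the full 30.0 min.

in all of them: substrate 0.020 M
- Sunday's: partner 0.0041 M; run made earlier
- Wednesday's: partner 0.063 M; run made earlier
- midnight: partner 0.0120 M; time 40 min
- summer: partner 0.0250 M; time 40 min
- spring: partner 0.00600 M; time 40 min
- winter: partner 0.0200 M; time 40 min
- noon: partner 0.0500 M; time 40 min
- dusk: partner 0.00300 M; time 40 min

| run | time / min | product / % | substrate / % |
|---|---|---|---|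
| Sunday's | 8.00 | 0 | 0.4 |
| Sunday's | 15.0 | 1.3 | 0 |
| Sunday's | 20.0 | 1.4 | 0 |
| Sunday's | 30.0 | 2.1 | 0 |
| Wednesday's | 2.50 | 2.4 | 5.9 |
| Wednesday's | 5.00 | 5.7 | 0.4 |
| Wednesday's | 12.0 | 14.8 | 0 |
| Wednesday's | 30.0 | 31.2 | 1.0 |

(scatter of a reading: 0.5 percentage points)

- ranking by amount of product, in percent of the substrate charged, from high to low, at 40 min (midnight / summer / spring / winter / noon / dusk)
- the amount of product, in percent of the substrate charged of the flask you put first, at 40 min
- the amount of product, in percent of the substrate charged of the flask you put last, at 40 min

- the numbers in the tables scatter with a standard deviation of 0.5 percentage points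

- First, the main step alone: read as a first-order loss, the substrate has a half-life of 0.612 min, far shorter than the 40 min asked. So this step adds nothing to our timing, and 91.7% of Wednesday's charge is unseen at 2.50 min.
- Next, we add a slow step that needs partner, taken as the rate-limiting step. Wednesday's last reading gives 363 M·s, our partner dose, [partner] times time per whole charge turned to product.
- Sunday's last reading, a separate run with much less partner, gives 351 M·s, though its small reading carries the scatter of 0.5 points.
- Dividing the dose by [partner] gives a clock: noon's is 121 min, longer than the 40 min asked. Our reckoning is therefore a straight line, 33.0% for noon and 1.98% for dusk, ranked by [partner].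
- Last, we add the bend in Wednesday's curve: the dose read at 12.0 min is 306 M·s, which puts noon at 39.2%. Reading at 30.0 min instead takes that down to the figure above, so we keep the later reading.
- The forecast gives noon > summer > winter > midnight > spring > dusk, with 31% first and 2.3% last, holding that “it is first order in partner”. Our ranking is the same, but our two amounts differ from its amounts.
- The flasks give noon > summer > winter > midnight > spring > dusk, with 31.7% for noon and 1.67% for dusk.

    substrate → intermediate A (k = 0.00971 s⁻¹)
    intermediate A ⇌ intermediate B (K = 8.30, k = 0.00805 s⁻¹)
    substrate + partner ⇌ intermediate C (K = 44.1 M⁻¹, k = 0.223 M⁻¹ s⁻¹)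
    partner + intermediate C → intermediate D (k = 2.02 M⁻¹ s⁻¹)
    intermediate D → product (k = 4.87 × 10⁻⁴ s⁻¹)

- The forecast held, and the dose read back from noon is 378 M·s, from dusk 432 M·s, against our 363 M·s. The neighbour is dusk with 0.012 M of partner, 0.600 equiv against dusk's smaller share. Its clock is 504 min, so our dose gives 7.93%. The flask gives 9.36%, with 4.61% of the charge still standing as intermediate D at 40.0 min.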